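**Plan**

Atom labels: ring B = C1 (CH3), C2, C3, C4 (side chain); ring A = C4a, C5 (H), C6 (CO2H), C7 (OH), C8 (OH), C8a; side chain = C11 (with C18H2OAc), C12, C13, C14, C15 (with CH3 and C16H2OAc).
Retrosynthesis: the acetates, the C6–CO2H bond (aryllithium/CO2) and the C7–O bond (formylation/Dakin) go first, leaving an 8-hydroxytetralin. Its C8 oxygen sits on the ring A carbon next to fusion carbon C8a, which is where a furan oxygen ends up when a 2-alkylfuran and a terminal alkyne joined by C4–C3–C2–C1 are cycloisomerised, so C4a–C8a and C7–C8 are cut together.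
The open-chain furan-yne is cut at C8a≡C8 (aldehyde homologation), at C4–C11 with return of the C2–O bond (ester-enolate Claisen), at the ester C–O bond, at C13=C14 (Wittig) and at C1–C2 (aldol).
Forward: an aldol fragment (furan, C4–C1, C8a) is esterified with a C18/C11–C16 acid, the Claisen rearrangement joins the whole chain, both alkenes are saturated and the alkyne is installed. One gold step then closes ring B and builds ring A, and ring A is oxygenated at C7 and carboxylated at C6 last.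
Stereochemistry: C1 comes from an oxazolidinone-controlled syn-aldol; its carbinol neighbour C2 is relayed to C4 and C11 through the chair Claisen transition state of the E(O)-enolate; C15 comes from methyl (S)-3-hydroxy-2-methylpropanoate; the gold step forms no stereocentre.

Key step: step 15

Remark: the two side-chain oxygens are carried as TBDPS ethers and the oxygen on the future alkyne carbon C8a as a TBS ether so that only the latter is released before the key step; the Wittig alkene of 12 is expected mainly Z and its geometry is irrelevant because it is saturated in step 11.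

**Route**

Step 1
Reactants: 1 (R)-4-benzyl-3-propionyloxazolidin-2-one; 2 (E)-3-(furan-2-yl)acrylaldehyde
Product: 4 (R)-4-benzyl-3-[(2R,3S,4E)-5-(furan-2-yl)-3-hydroxy-2-methylpent-4-enoyl]oxazolidin-2-one, via boron Z-enolate 3 (not isolated)
Conditions: n-Bu2BOTf, i-Pr2NEt, CH2Cl2, 0 °C; 2, −78 to 0 °C; then pH 7 buffer, MeOH, H2O2, 0 °C
Reagents that add atoms: none
Why: Evans syn-aldol, in which the Z-boron enolate adds to the aldehyde through a closed six-membered chair on the enolate face away from the benzyl group, so the (R)-auxiliary fixes both the methyl-bearing carbon (later C1) and the carbinol carbon (later C2) as the 2,3-syn pair.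

Step 2
Reactants: 4 (R)-4-benzyl-3-[(2R,3S,4E)-5-(furan-2-yl)-3-hydroxy-2-methylpent-4-enoyl]oxazolidin-2-one
Product: 5 (2S,3S,4E)-5-(furan-2-yl)-2-methylpent-4-ene-1,3-diol
Conditions: LiBH4, MeOH (1 equiv), THF, 0 °C
Reagents that add atoms: none
Why: Reductive cleavage of the N-acyl oxazolidinone by borohydride attack on the exocyclic imide carbonyl gives the 1,3-diol without change at either stereocentre and releases the auxiliary intact.

Step 3
Reactants: 5 (2S,3S,4E)-5-(furan-2-yl)-2-methylpent-4-ene-1,3-diol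
Product: 6 (1E,3S,4S)-5-(tert-butyldimethylsilyloxy)-1-(furan-2-yl)-4-methylpent-1-en-3-ol
Conditions: TBSCl (1.05 equiv), imidazole, CH2Cl2, −20 to 0 °C
Reagents that add atoms: tert-butyldimethylsilyl chloride, CC(C)(C)[Si](C)(C)Cl
Why: Silyl ether formation under steric control, the primary hydroxyl reacting much faster with the bulky silyl chloride than the secondary allylic one, which must stay free for the esterification.

Step 4
Reactants: 7 methyl (S)-3-hydroxy-2-methylpropanoate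
Product: 8 methyl (S)-3-(tert-butyldiphenylsilyloxy)-2-methylpropanoate
Conditions: TBDPSCl, imidazole, CH2Cl2, rt
Reagents that add atoms: tert-butyl(chloro)diphenylsilane, CC(C)(C)[Si](Cl)(c1ccccc1)c1ccccc1
Why: Silyl ether formation on the only hydroxyl, with a silyl group chosen to outlast the acid that later removes the TBS group.

Step 5
Reactants: 8 methyl (S)-3-(tert-butyldiphenylsilyloxy)-2-methylpropanoate
Product: 9 (S)-3-(tert-butyldiphenylsilyloxy)-2-methylpropanal
Conditions: i-Bu2AlH (1.05 equiv), CH2Cl2, −78 °C; aq. potassium sodium tartrate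
Reagents that add atoms: none
Why: Partial reduction of the ester to the aldehyde with one equivalent of aluminium hydride at low temperature, under which the α-methyl stereocentre (later C15) is not epimerised.

Step 6
Reactants: 9 (S)-3-(tert-butyldiphenylsilyloxy)-2-methylpropanal; 10 (3-carboxypropyl)triphenylphosphonium bromide
Product: 12 (4Z,6R)-7-(tert-butyldiphenylsilyloxy)-6-methylhept-4-enoic acid, via ylide carboxylate 11 (not isolated)
Conditions: 10, NaN(SiMe3)2 (2.1 equiv), THF, 0 °C; 9, −78 °C to rt; then 1 M HCl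
Reagents that add atoms: none
Why: Wittig olefination with a non-stabilised ylide forms C13=C14 (mainly Z) and brings in C12, C11 and the C18 carboxyl in one operation, the low temperature preserving the adjacent C15 centre.

Step 7
Reactants: 6 (1E,3S,4S)-5-(tert-butyldimethylsilyloxy)-1-(furan-2-yl)-4-methylpent-1-en-3-ol; 12 (4Z,6R)-7-(tert-butyldiphenylsilyloxy)-6-methylhept-4-enoic acid
Product: 13 (1E,3S,4S)-5-(tert-butyldimethylsilyloxy)-1-(furan-2-yl)-4-methylpent-1-en-3-yl (4Z,6R)-7-(tert-butyldiphenylsilyloxy)-6-methylhept-4-enoate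
Conditions: DCC, DMAP (cat.), CH2Cl2, 0 °C to rt
Reagents that add atoms: none
Why: Steglich esterification acylates the secondary allylic oxygen under non-acidic conditions, so the acid-sensitive furyl allylic system does not ionise and C2 keeps its configuration.

Step 8
Reactants: 13 (1E,3S,4S)-5-(tert-butyldimethylsilyloxy)-1-(furan-2-yl)-4-methylpent-1-en-3-yl (4Z,6R)-7-(tert-butyldiphenylsilyloxy)-6-methylhept-4-enoate
Product: 17 (2S,3S,4E,6R)-7-(tert-butyldimethylsilyloxy)-2-[(2Z,4R)-5-(tert-butyldiphenylsilyloxy)-4-methylpent-2-en-1-yl]-3-(furan-2-yl)-6-methylhept-4-enoic acid, via lithium E(O)-enolate 14 (not isolated), via silyl ketene acetal 15 (not isolated), via trimethylsilyl ester 16 (not isolated)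
Conditions: LiN(i-Pr)2 (1.2 equiv), THF, −78 °C; Me3SiCl, −78 °C to rt, then 40 °C; dilute HCl
Reagents that add atoms: none
Why: Ireland–Claisen rearrangement in which kinetic deprotonation in THF gives the E(O)-enolate (C12 chain cis to the allylic oxygen) and its silyl ketene acetal rearranges through a chair with the C1-bearing group on C2 equatorial, so the C2–O bond is exchanged suprafacially for the C4–C11 bond, which sets C4 (S) from the (S)-carbinol, sets C11 (S, anti to the furyl group) from the axial C12 chain, and leaves an (E)-C2=C3 alkene.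

Step 9
Reactants: 17 (2S,3S,4E,6R)-7-(tert-butyldimethylsilyloxy)-2-[(2Z,4R)-5-(tert-butyldiphenylsilyloxy)-4-methylpent-2-en-1-yl]-3-(furan-2-yl)-6-methylhept-4-enoic acid
Product: 18 (2S,3S,4E,6R)-7-(tert-butyldimethylsilyloxy)-2-[(2Z,4R)-5-(tert-butyldiphenylsilyloxy)-4-methylpent-2-en-1-yl]-3-(furan-2-yl)-6-methylhept-4-en-1-ol
Conditions: LiAlH4, THF, 0 °C to rt
Reagents that add atoms: none
Why: Hydride reduction of the carboxylic acid to the primary alcohol (C18–OH), which leaves silyl ethers, isolated alkenes and the furan untouched.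

Step 10
Reactants: 18 (2S,3S,4E,6R)-7-(tert-butyldimethylsilyloxy)-2-[(2Z,4R)-5-(tert-butyldiphenylsilyloxy)-4-methylpent-2-en-1-yl]-3-(furan-2-yl)-6-methylhept-4-en-1-ol
Product: 19 (2S,3S,4E,6R)-7-(tert-butyldimethylsilyloxy)-1-(tert-butyldiphenylsilyloxy)-2-[(2Z,4R)-5-(tert-butyldiphenylsilyloxy)-4-methylpent-2-en-1-yl]-3-(furan-2-yl)-6-methylhept-4-ene
Conditions: TBDPSCl, imidazole, DMF, rt
Reagents that add atoms: tert-butyl(chloro)diphenylsilane, CC(C)(C)[Si](Cl)(c1ccccc1)c1ccccc1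
Why: Silyl ether formation on the new primary hydroxyl gives the side chain its second robust silyl ether.

Step 11
Reactants: 19 (2S,3S,4E,6R)-7-(tert-butyldimethylsilyloxy)-1-(tert-butyldiphenylsilyloxy)-2-[(2Z,4R)-5-(tert-butyldiphenylsilyloxy)-4-methylpent-2-en-1-yl]-3-(furan-2-yl)-6-methylhept-4-ene
Product: 20 (2R,5S,6S,10R)-1-(tert-butyldimethylsilyloxy)-11-(tert-butyldiphenylsilyloxy)-6-[(tert-butyldiphenylsilyloxy)methyl]-5-(furan-2-yl)-2,10-dimethylundecane
Conditions: TsNHNH2 (excess, in portions), NaOAc, DME/H2O, reflux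
Reagents that add atoms: none
Why: Diimide reduction transfers H2 concertedly and syn to both disubstituted alkenes without a metal hydride, so C2=C3 cannot migrate into conjugation with the furan and erase C4, and the furan is not reduced.

Step 12
Reactants: 20 (2R,5S,6S,10R)-1-(tert-butyldimethylsilyloxy)-11-(tert-butyldiphenylsilyloxy)-6-[(tert-butyldiphenylsilyloxy)methyl]-5-(furan-2-yl)-2,10-dimethylundecane
Product: 21 (2R,5S,6S,10R)-11-(tert-butyldiphenylsilyloxy)-6-[(tert-butyldiphenylsilyloxy)methyl]-5-(furan-2-yl)-2,10-dimethylundecan-1-ol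
Conditions: camphorsulfonic acid (cat.), MeOH/CH2Cl2, 0 °C
Reagents that add atoms: none
Why: Acid-catalysed methanolysis is much faster for the primary TBS ether than for the two TBDPS ethers, so only the C8a oxygen is set free.

Step 13
Reactants: 21 (2R,5S,6S,10R)-11-(tert-butyldiphenylsilyloxy)-6-[(tert-butyldiphenylsilyloxy)methyl]-5-(furan-2-yl)-2,10-dimethylundecan-1-ol
Product: 22 (2R,5S,6S,10R)-11-(tert-butyldiphenylsilyloxy)-6-[(tert-butyldiphenylsilyloxy)methyl]-5-(furan-2-yl)-2,10-dimethylundecanal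
Conditions: DMP (1,1,1-triacetoxy-1,1-dihydro-1,2-benziodoxol-3(1H)-one), pyridine, CH2Cl2, 0 °C to rt
Reagents that add atoms: none
Why: Periodinane oxidation of the primary alcohol to the aldehyde under buffered, non-enolising conditions keeps the α-methyl stereocentre C1.

Step 14
Reactants: 22 (2R,5S,6S,10R)-11-(tert-butyldiphenylsilyloxy)-6-[(tert-butyldiphenylsilyloxy)methyl]-5-(furan-2-yl)-2,10-dimethylundecanal
Product: 23 2-[(3R,6S,7S,11R)-12-(tert-butyldiphenylsilyloxy)-7-[(tert-butyldiphenylsilyloxy)methyl]-3,11-dimethyldodec-1-yn-6-yl]furan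
Conditions: dimethyl (1-diazo-2-oxopropyl)phosphonate, K2CO3, MeOH, 0 °C to rt
Reagents that add atoms: dimethyl (1-diazo-2-oxopropyl)phosphonate, CC(=O)C(=[N+]=[N-])P(=O)(OC)OC
Why: Ohira–Bestmann alkynylation (Seyferth–Gilbert homologation with the diazomethylphosphonate made in situ) turns the aldehyde into the terminal alkyne by adding C8 under carbonate conditions mild enough for C1 to survive.

Step 15
Reactants: 23 2-[(3R,6S,7S,11R)-12-(tert-butyldiphenylsilyloxy)-7-[(tert-butyldiphenylsilyloxy)methyl]-3,11-dimethyldodec-1-yn-6-yl]furan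
Product: 28 (5S,8R)-5-[(2S,6R)-1,7-bis(tert-butyldiphenylsilyloxy)-6-methylheptan-2-yl]-8-methyl-5,6,7,8-tetrahydronaphthalen-1-ol, via cyclopropyl gold carbenoid 24 (not isolated), via dienal gold carbenoid 25 (not isolated), via oxepine 26 (not isolated), via arene oxide 27 (not isolated)
Conditions: Ph3PAuNTf2 (5 mol %), dry CH2Cl2, rt
Reagents that add atoms: none
Why: Cationic monovalent gold π-activates the terminal alkyne, the furan C2=C3 bond attacks its internal carbon to give cyclopropyl carbenoid 24, this opens to the (Z)-dienal carbenoid 25, the aldehyde oxygen closes onto the carbenoid carbon to give oxepine 26 in equilibrium with arene oxide 27, and 27 opens to the phenol with the oxygen on the former terminal alkyne carbon C8. The closest known reaction type is this same gold-catalysed furan-yne phenol synthesis with furfuryl propargyl ethers, amines and malonates and with all-carbon tethers leading to indanols, so the four-carbon all-carbon tether is an application to a new substrate. Ring B closes by 6-exo-dig attack of furan C2 on the alkyne (bond C4a–C8a), and ring A closes by the 6π electrocyclisation of the oxepine to the arene oxide (bond C7–C8). No stereocentre is formed; C1 and C4 lie on the tether, are not touched, and their trans substituents can both sit pseudo-equatorially in the folded tether. The step needs chemoselectivity for the phenol pathway over alkyne hydration and oligomerisation, which the dry non-coordinating medium, the unhindered terminal alkyne and the electron-rich unsubstituted furan C2=C3 bond secure; the hydroxyl position at C8, ortho to C8a, is fixed by the mechanism, and the silyl ethers are inert.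

Step 16
Reactants: 28 (5S,8R)-5-[(2S,6R)-1,7-bis(tert-butyldiphenylsilyloxy)-6-methylheptan-2-yl]-8-methyl-5,6,7,8-tetrahydronaphthalen-1-ol
Product: 29 (5S,8R)-5-[(2S,6R)-1,7-bis(tert-butyldiphenylsilyloxy)-6-methylheptan-2-yl]-1-hydroxy-8-methyl-5,6,7,8-tetrahydronaphthalene-2-carbaldehyde
Conditions: MgCl2, Et3N, (CH2O)n, THF, reflux; then 1 M HCl
Reagents that add atoms: formaldehyde (as paraformaldehyde), C=O
Why: Casnati–Skattebøl ortho-formylation, in which the magnesium phenoxide delivers formaldehyde to the ortho carbon and a second equivalent accepts hydride; C7 is the only free ortho position because C8a is substituted.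

Step 17
Reactants: 29 (5S,8R)-5-[(2S,6R)-1,7-bis(tert-butyldiphenylsilyloxy)-6-methylheptan-2-yl]-1-hydroxy-8-methyl-5,6,7,8-tetrahydronaphthalene-2-carbaldehyde
Product: 31 (5S,8R)-5-[(2S,6R)-1,7-bis(tert-butyldiphenylsilyloxy)-6-methylheptan-2-yl]-8-methyl-5,6,7,8-tetrahydronaphthalene-1,2-diol, via aryl formate 30 (not isolated)
Conditions: H2O2 (30 % aq.), NaOH, THF/H2O, 0 °C, argon; then dilute HCl
Reagents that add atoms: hydrogen peroxide, OO
Why: Dakin oxidation, in which hydroperoxide adds to the ortho-hydroxy aldehyde, aryl migration gives the formate and its hydrolysis in the basic medium leaves the C7 hydroxyl.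

Step 18
Reactants: 31 (5S,8R)-5-[(2S,6R)-1,7-bis(tert-butyldiphenylsilyloxy)-6-methylheptan-2-yl]-8-methyl-5,6,7,8-tetrahydronaphthalene-1,2-diol
Product: 32 (5S,8R)-5-[(2S,6R)-1,7-bis(tert-butyldiphenylsilyloxy)-6-methylheptan-2-yl]-1,2-bis(methoxymethoxy)-8-methyl-5,6,7,8-tetrahydronaphthalene
Conditions: NaH, MOMCl, THF/DMF, 0 °C to rt
Reagents that add atoms: chloromethyl methyl ether, COCCl
Why: Williamson-type O-alkylation of both phenoxides protects the catechol and supplies the directing group for the metalation.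

Step 19
Reactants: 32 (5S,8R)-5-[(2S,6R)-1,7-bis(tert-butyldiphenylsilyloxy)-6-methylheptan-2-yl]-1,2-bis(methoxymethoxy)-8-methyl-5,6,7,8-tetrahydronaphthalene
Product: 34 (5R,8S)-8-[(2S,6R)-1,7-bis(tert-butyldiphenylsilyloxy)-6-methylheptan-2-yl]-3,4-bis(methoxymethoxy)-5-methyl-5,6,7,8-tetrahydronaphthalene-2-carboxylic acid, via C6 aryllithium 33 (not isolated)
Conditions: s-BuLi, TMEDA, THF, −78 °C; CO2; then dilute HCl to pH 4
Reagents that add atoms: carbon dioxide, O=C=O
Why: Directed ortho-metalation, in which the C7 OMOM oxygen guides lithiation to C6 (the only ring position ortho to an acetal oxygen) and the aryllithium is carboxylated by CO2.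

Step 20
Reactants: 34 (5R,8S)-8-[(2S,6R)-1,7-bis(tert-butyldiphenylsilyloxy)-6-methylheptan-2-yl]-3,4-bis(methoxymethoxy)-5-methyl-5,6,7,8-tetrahydronaphthalene-2-carboxylic acid
Product: 35 (5R,8S)-8-[(2S,6R)-1,7-dihydroxy-6-methylheptan-2-yl]-3,4-bis(methoxymethoxy)-5-methyl-5,6,7,8-tetrahydronaphthalene-2-carboxylic acid
Conditions: n-Bu4NF, THF, rt; then dilute HCl to pH 4
Reagents that add atoms: none
Why: Fluoride-induced cleavage of both silyl ethers, driven by Si–F bond formation, leaves the MOM acetals and the carboxylate unchanged.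

Step 21
Reactants: 35 (5R,8S)-8-[(2S,6R)-1,7-dihydroxy-6-methylheptan-2-yl]-3,4-bis(methoxymethoxy)-5-methyl-5,6,7,8-tetrahydronaphthalene-2-carboxylic acid
Product: 37 (5R,8S)-8-[(2S,6R)-1,7-diacetoxy-6-methylheptan-2-yl]-3,4-bis(methoxymethoxy)-5-methyl-5,6,7,8-tetrahydronaphthalene-2-carboxylic acid, via mixed acetic anhydride 36 (not isolated)
Conditions: Ac2O, pyridine, DMAP (cat.), CH2Cl2, 0 °C to rt; then THF/H2O
Reagents that add atoms: acetic anhydride, CC(=O)OC(C)=O
Why: Nucleophile-catalysed acylation of the two primary alcohols, the mixed anhydride formed at the carboxyl group being hydrolysed back to the acid on aqueous work-up while the alkyl acetates persist.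

Step 22
Reactants: 37 (5R,8S)-8-[(2S,6R)-1,7-diacetoxy-6-methylheptan-2-yl]-3,4-bis(methoxymethoxy)-5-methyl-5,6,7,8-tetrahydronaphthalene-2-carboxylic acid
Product: 38 (5R,8S)-8-[(2S,6R)-1,7-diacetoxy-6-methylheptan-2-yl]-3,4-dihydroxy-5-methyl-5,6,7,8-tetrahydronaphthalene-2-carboxylic acid (target CNP0245723.1)
Conditions: CF3CO2H, CH2Cl2, H2O (3 equiv), 0 °C to rt
Reagents that add atoms: none
Why: Acid-catalysed hydrolysis of the two aryl MOM acetals under conditions too mild and too poor in nucleophile to cleave primary acetates gives the catechol acid.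

**Compound list**

1 | (R)-4-benzyl-3-propionyloxazolidin-2-one | CCC(=O)N1[C@H](Cc2ccccc2)COC1=O | starting material
2 | (E)-3-(furan-2-yl)acrylaldehyde | O=C/C=C/c1ccco1 | starting material
3 | dibutylboron (Z)-enolate of 1 | C/C=C(\OB(CCCC)CCCC)N1[C@H](Cc2ccccc2)COC1=O | intermediate
4 | (R)-4-benzyl-3-[(2R,3S,4E)-5-(furan-2-yl)-3-hydroxy-2-methylpent-4-enoyl]oxazolidin-2-one | o1cccc1/C=C/[C@H](O)[C@@H](C)C(=O)N1[C@H](Cc2ccccc2)COC1=O | intermediate
5 | (2S,3S,4E)-5-(furan-2-yl)-2-methylpent-4-ene-1,3-diol | o1cccc1/C=C/[C@H](O)[C@@H](C)CO | intermediate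
6 | (1E,3S,4S)-5-(tert-butyldimethylsilyloxy)-1-(furan-2-yl)-4-methylpent-1-en-3-ol | o1cccc1/C=C/[C@H](O)[C@@H](C)CO[Si](C)(C)C(C)(C)C | intermediate
7 | methyl (S)-3-hydroxy-2-methylpropanoate | OC[C@H](C)C(=O)OC | starting material
8 | methyl (S)-3-(tert-butyldiphenylsilyloxy)-2-methylpropanoate | CC(C)(C)[Si](c1ccccc1)(c1ccccc1)OC[C@H](C)C(=O)OC | intermediate
9 | (S)-3-(tert-butyldiphenylsilyloxy)-2-methylpropanal | CC(C)(C)[Si](c1ccccc1)(c1ccccc1)OC[C@H](C)C=O | intermediate
10 | (3-carboxypropyl)triphenylphosphonium bromide | OC(=O)CCC[P+](c1ccccc1)(c1ccccc1)c1ccccc1.[Br-] | starting material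
11 | sodium 4-(triphenyl-λ5-phosphanylidene)butanoate | [Na+].[O-]C(=O)CCC=P(c1ccccc1)(c1ccccc1)c1ccccc1 | intermediate
12 | (4Z,6R)-7-(tert-butyldiphenylsilyloxy)-6-methylhept-4-enoic acid | CC(C)(C)[Si](c1ccccc1)(c1ccccc1)OC[C@H](C)/C=C\CCC(=O)O | intermediate
13 | (1E,3S,4S)-5-(tert-butyldimethylsilyloxy)-1-(furan-2-yl)-4-methylpent-1-en-3-yl (4Z,6R)-7-(tert-butyldiphenylsilyloxy)-6-methylhept-4-enoate | o1cccc1/C=C/[C@H](OC(=O)CC/C=C\[C@@H](C)CO[Si](c2ccccc2)(c2ccccc2)C(C)(C)C)[C@@H](C)CO[Si](C)(C)C(C)(C)C | intermediate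
14 | lithium E(O)-enolate of 13 (C12 chain cis to the allylic oxygen) | o1cccc1/C=C/[C@H](O/C(O[Li])=C\C/C=C\[C@@H](C)CO[Si](c2ccccc2)(c2ccccc2)C(C)(C)C)[C@@H](C)CO[Si](C)(C)C(C)(C)C | intermediate
15 | (E)-trimethylsilyl ketene acetal of 13 (C12 chain trans to OSiMe3) | o1cccc1/C=C/[C@H](O/C(O[Si](C)(C)C)=C\C/C=C\[C@@H](C)CO[Si](c2ccccc2)(c2ccccc2)C(C)(C)C)[C@@H](C)CO[Si](C)(C)C(C)(C)C | intermediate
16 | trimethylsilyl ester of 17 | CC(C)(C)[Si](c1ccccc1)(c1ccccc1)OC[C@H](C)/C=C\C[C@H](C(=O)O[Si](C)(C)C)[C@@H](c1ccco1)/C=C/[C@@H](C)CO[Si](C)(C)C(C)(C)C | intermediate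
17 | (2S,3S,4E,6R)-7-(tert-butyldimethylsilyloxy)-2-[(2Z,4R)-5-(tert-butyldiphenylsilyloxy)-4-methylpent-2-en-1-yl]-3-(furan-2-yl)-6-methylhept-4-enoic acid | CC(C)(C)[Si](c1ccccc1)(c1ccccc1)OC[C@H](C)/C=C\C[C@H](C(=O)O)[C@@H](c1ccco1)/C=C/[C@@H](C)CO[Si](C)(C)C(C)(C)C | intermediate
18 | (2S,3S,4E,6R)-7-(tert-butyldimethylsilyloxy)-2-[(2Z,4R)-5-(tert-butyldiphenylsilyloxy)-4-methylpent-2-en-1-yl]-3-(furan-2-yl)-6-methylhept-4-en-1-ol | CC(C)(C)[Si](c1ccccc1)(c1ccccc1)OC[C@H](C)/C=C\C[C@H](CO)[C@@H](c1ccco1)/C=C/[C@@H](C)CO[Si](C)(C)C(C)(C)C | intermediate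
19 | (2S,3S,4E,6R)-7-(tert-butyldimethylsilyloxy)-1-(tert-butyldiphenylsilyloxy)-2-[(2Z,4R)-5-(tert-butyldiphenylsilyloxy)-4-methylpent-2-en-1-yl]-3-(furan-2-yl)-6-methylhept-4-ene | CC(C)(C)[Si](c1ccccc1)(c1ccccc1)OC[C@H](C)/C=C\C[C@H](CO[Si](c1ccccc1)(c1ccccc1)C(C)(C)C)[C@@H](c1ccco1)/C=C/[C@@H](C)CO[Si](C)(C)C(C)(C)C | intermediate
20 | (2R,5S,6S,10R)-1-(tert-butyldimethylsilyloxy)-11-(tert-butyldiphenylsilyloxy)-6-[(tert-butyldiphenylsilyloxy)methyl]-5-(furan-2-yl)-2,10-dimethylundecane | CC(C)(C)[Si](c1ccccc1)(c1ccccc1)OC[C@H](C)CCC[C@H](CO[Si](c1ccccc1)(c1ccccc1)C(C)(C)C)[C@@H](c1ccco1)CC[C@@H](C)CO[Si](C)(C)C(C)(C)C | intermediate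
21 | (2R,5S,6S,10R)-11-(tert-butyldiphenylsilyloxy)-6-[(tert-butyldiphenylsilyloxy)methyl]-5-(furan-2-yl)-2,10-dimethylundecan-1-ol | CC(C)(C)[Si](c1ccccc1)(c1ccccc1)OC[C@H](C)CCC[C@H](CO[Si](c1ccccc1)(c1ccccc1)C(C)(C)C)[C@@H](c1ccco1)CC[C@@H](C)CO | intermediate
22 | (2R,5S,6S,10R)-11-(tert-butyldiphenylsilyloxy)-6-[(tert-butyldiphenylsilyloxy)methyl]-5-(furan-2-yl)-2,10-dimethylundecanal | CC(C)(C)[Si](c1ccccc1)(c1ccccc1)OC[C@H](C)CCC[C@H](CO[Si](c1ccccc1)(c1ccccc1)C(C)(C)C)[C@@H](c1ccco1)CC[C@@H](C)C=O | intermediate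
23 | 2-[(3R,6S,7S,11R)-12-(tert-butyldiphenylsilyloxy)-7-[(tert-butyldiphenylsilyloxy)methyl]-3,11-dimethyldodec-1-yn-6-yl]furan (key-step precursor) | CC(C)(C)[Si](c1ccccc1)(c1ccccc1)OC[C@H](C)CCC[C@H](CO[Si](c1ccccc1)(c1ccccc1)C(C)(C)C)[C@@H](c1ccco1)CC[C@@H](C)C#C | intermediate
24 | cyclopropyl carbenoid cation [(Ph3P)Au=CH–R]+ (cyclopropane from furan C2 and C3 and the internal alkyne carbon; ring B closed) | CC(C)(C)[Si](c1ccccc1)(c1ccccc1)OC[C@H](C)CCC[C@H](CO[Si](c1ccccc1)(c1ccccc1)C(C)(C)C)[C@@H]4CC[C@@H](C)C2(C=[Au][P+](c5ccccc5)(c5ccccc5)c5ccccc5)C3C=COC243 | intermediate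
25 | ring-opened (Z)-dienal carbenoid cation [(Ph3P)Au=CH–R']+ | CC(C)(C)[Si](c1ccccc1)(c1ccccc1)OC[C@H](C)CCC[C@H](CO[Si](c1ccccc1)(c1ccccc1)C(C)(C)C)[C@@H]1CC[C@@H](C)C(C=[Au][P+](c5ccccc5)(c5ccccc5)c5ccccc5)=C1/C=C\C=O | intermediate
26 | ring B-fused oxepine (oxygen between C7 and C8) | CC(C)(C)[Si](c1ccccc1)(c1ccccc1)OC[C@H](C)CCC[C@H](CO[Si](c1ccccc1)(c1ccccc1)C(C)(C)C)[C@@H]1CC[C@@H](C)C2=COC=CC=C12 | intermediate
27 | C7–C8 arene oxide (epoxide face not defined) | CC(C)(C)[Si](c1ccccc1)(c1ccccc1)OC[C@H](C)CCC[C@H](CO[Si](c1ccccc1)(c1ccccc1)C(C)(C)C)[C@@H]1CC[C@@H](C)C2=C1C=CC3OC23 | intermediate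
28 | (5S,8R)-5-[(2S,6R)-1,7-bis(tert-butyldiphenylsilyloxy)-6-methylheptan-2-yl]-8-methyl-5,6,7,8-tetrahydronaphthalen-1-ol (key-step product) | CC(C)(C)[Si](c1ccccc1)(c1ccccc1)OC[C@H](C)CCC[C@H](CO[Si](c1ccccc1)(c1ccccc1)C(C)(C)C)[C@@H]1CC[C@@H](C)c2c1cccc2O | intermediate
29 | (5S,8R)-5-[(2S,6R)-1,7-bis(tert-butyldiphenylsilyloxy)-6-methylheptan-2-yl]-1-hydroxy-8-methyl-5,6,7,8-tetrahydronaphthalene-2-carbaldehyde | CC(C)(C)[Si](c1ccccc1)(c1ccccc1)OC[C@H](C)CCC[C@H](CO[Si](c1ccccc1)(c1ccccc1)C(C)(C)C)[C@@H]1CC[C@@H](C)c2c1ccc(C=O)c2O | intermediate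
30 | (5S,8R)-5-[(2S,6R)-1,7-bis(tert-butyldiphenylsilyloxy)-6-methylheptan-2-yl]-1-hydroxy-8-methyl-5,6,7,8-tetrahydronaphthalen-2-yl formate | CC(C)(C)[Si](c1ccccc1)(c1ccccc1)OC[C@H](C)CCC[C@H](CO[Si](c1ccccc1)(c1ccccc1)C(C)(C)C)[C@@H]1CC[C@@H](C)c2c1ccc(OC=O)c2O | intermediate
31 | (5S,8R)-5-[(2S,6R)-1,7-bis(tert-butyldiphenylsilyloxy)-6-methylheptan-2-yl]-8-methyl-5,6,7,8-tetrahydronaphthalene-1,2-diol | CC(C)(C)[Si](c1ccccc1)(c1ccccc1)OC[C@H](C)CCC[C@H](CO[Si](c1ccccc1)(c1ccccc1)C(C)(C)C)[C@@H]1CC[C@@H](C)c2c1ccc(O)c2O | intermediate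
32 | (5S,8R)-5-[(2S,6R)-1,7-bis(tert-butyldiphenylsilyloxy)-6-methylheptan-2-yl]-1,2-bis(methoxymethoxy)-8-methyl-5,6,7,8-tetrahydronaphthalene | CC(C)(C)[Si](c1ccccc1)(c1ccccc1)OC[C@H](C)CCC[C@H](CO[Si](c1ccccc1)(c1ccccc1)C(C)(C)C)[C@@H]1CC[C@@H](C)c2c1ccc(OCOC)c2OCOC | intermediate
33 | C6 aryllithium of 32 | CC(C)(C)[Si](c1ccccc1)(c1ccccc1)OC[C@H](C)CCC[C@H](CO[Si](c1ccccc1)(c1ccccc1)C(C)(C)C)[C@@H]1CC[C@@H](C)c2c1cc([Li])c(OCOC)c2OCOC | intermediate
34 | (5R,8S)-8-[(2S,6R)-1,7-bis(tert-butyldiphenylsilyloxy)-6-methylheptan-2-yl]-3,4-bis(methoxymethoxy)-5-methyl-5,6,7,8-tetrahydronaphthalene-2-carboxylic acid | CC(C)(C)[Si](c1ccccc1)(c1ccccc1)OC[C@H](C)CCC[C@H](CO[Si](c1ccccc1)(c1ccccc1)C(C)(C)C)[C@@H]1CC[C@@H](C)c2c1cc(C(=O)O)c(OCOC)c2OCOC | intermediate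
35 | (5R,8S)-8-[(2S,6R)-1,7-dihydroxy-6-methylheptan-2-yl]-3,4-bis(methoxymethoxy)-5-methyl-5,6,7,8-tetrahydronaphthalene-2-carboxylic acid | OC[C@H](C)CCC[C@H](CO)[C@@H]1CC[C@@H](C)c2c1cc(C(=O)O)c(OCOC)c2OCOC | intermediate
36 | mixed acetic anhydride of 37 | CC(=O)OC[C@H](C)CCC[C@H](COC(C)=O)[C@@H]1CC[C@@H](C)c2c1cc(C(=O)OC(C)=O)c(OCOC)c2OCOC | intermediate
37 | (5R,8S)-8-[(2S,6R)-1,7-diacetoxy-6-methylheptan-2-yl]-3,4-bis(methoxymethoxy)-5-methyl-5,6,7,8-tetrahydronaphthalene-2-carboxylic acid | CC(=O)OC[C@H](C)CCC[C@H](COC(C)=O)[C@@H]1CC[C@@H](C)c2c1cc(C(=O)O)c(OCOC)c2OCOC | intermediate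
38 | (5R,8S)-8-[(2S,6R)-1,7-diacetoxy-6-methylheptan-2-yl]-3,4-dihydroxy-5-methyl-5,6,7,8-tetrahydronaphthalene-2-carboxylic acid (1R,4S,11S,15R in the labels of the plan) | CC(=O)OC[C@H](C)CCC[C@H](COC(C)=O)[C@@H]1CC[C@@H](C)c2c1cc(C(=O)O)c(O)c2O | target

**Step count and risks**

Total step count: 22. Longest linear sequence: 19 steps (steps 1–3 or 4–6, then 7–22).

Step 15 is the most likely to fail. The 6-exo-dig closure of a flexible all-carbon tether may be slow, so that alkyne hydration, oligomerisation or simple furan hydroarylation consumes the substrate before the phenol pathway is entered. The fallback sets out from alkyne 23 and forms the same two bonds thermally. The lithium acetylide of 23 (n-BuLi, THF, −78 °C) is acylated with N-methoxy-N-methylacetamide to the alkynyl methyl ketone F1. An intramolecular Diels–Alder reaction of the furan with this activated alkyne (toluene, reflux, or Me2AlCl at low temperature) gives the oxanorbornadiene F2, with C4a–C8a and C7–C8 formed. Acid (TsOH or BF3·OEt2) cleaves the tertiary C4a–O bond and aromatises to the 8-acetyl-7-hydroxytetralin F3. Dakin oxidation of this ortho-hydroxyaryl ketone (H2O2, NaOH) exchanges the acetyl group for a hydroxyl and rejoins the route at catechol 31, steps 16 and 17 then being unnecessary.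

Step 8 is the second risk. Enolisation may not be fully E(O)-selective, which erodes the configuration at C11, and the electron-rich furyl allylic ester may ionise or eliminate before it rearranges. The fallback separates the two stereocentres and sets out from alcohol 6 and aldehyde 9. Alcohol 6 is acetylated (Ac2O, pyridine) to the acetate F4, whose Ireland–Claisen rearrangement has no enolate geometry and gives the acid F5 with C4 set by the same chirality transfer. F5 is attached to (S)-4-benzyloxazolidin-2-one (PivCl, Et3N; lithiated auxiliary) to give the N-acyl oxazolidinone F6. In parallel, aldehyde 9 is converted by Wittig reaction with (2-hydroxyethyl)triphenylphosphonium bromide into the (Z)-allylic alcohol F7 and then (CBr4, PPh3) into the (Z)-allylic bromide F8. Alkylation of the sodium enolate of F6 with F8 (NaN(SiMe3)2, THF, −78 °C) gives the alkylated imide F9, with C11 now set by the auxiliary on the enolate face away from the benzyl group. LiBH4 reduction then rejoins the route at alcohol 18.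

Step 11 is the third risk. The (E)-C2=C3 alkene is flanked by two tertiary carbons and may be saturated only partly while diimide is lost by disproportionation. The fallback sets out from alcohol 18 and uses hydroxyl-directed homogeneous hydrogenation with [Ir(cod)(PCy3)(py)]PF6 under H2 in CH2Cl2, which should reduce both alkenes without reducing the furan and give the saturated alcohol F10. Silylation of F10 (TBDPSCl, imidazole) rejoins the route at compound 20.

**Further compounds**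

F1 | step 15 | (5R,8S,9S,13R)-14-(tert-butyldiphenylsilyloxy)-9-[(tert-butyldiphenylsilyloxy)methyl]-8-(furan-2-yl)-5,13-dimethyltetradec-3-yn-2-one | CC(C)(C)[Si](c1ccccc1)(c1ccccc1)OC[C@H](C)CCC[C@H](CO[Si](c1ccccc1)(c1ccccc1)C(C)(C)C)[C@@H](c1ccco1)CC[C@@H](C)C#CC(C)=O
F2 | step 15 | oxanorbornadiene cycloadduct of F1 (oxygen bridge between C4a and C7, acetyl on C8, bridge configuration not defined) | CC(C)(C)[Si](c1ccccc1)(c1ccccc1)OC[C@H](C)CCC[C@H](CO[Si](c1ccccc1)(c1ccccc1)C(C)(C)C)[C@@H]4CC[C@@H](C)C2=C(C(C)=O)C3OC24C=C3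
F3 | step 15 | 1-[(5S,8R)-5-[(2S,6R)-1,7-bis(tert-butyldiphenylsilyloxy)-6-methylheptan-2-yl]-2-hydroxy-8-methyl-5,6,7,8-tetrahydronaphthalen-1-yl]ethan-1-one | CC(C)(C)[Si](c1ccccc1)(c1ccccc1)OC[C@H](C)CCC[C@H](CO[Si](c1ccccc1)(c1ccccc1)C(C)(C)C)[C@@H]1CC[C@@H](C)c2c1ccc(O)c2C(C)=O
F4 | step 8 | (1E,3S,4S)-5-(tert-butyldimethylsilyloxy)-1-(furan-2-yl)-4-methylpent-1-en-3-yl acetate | o1cccc1/C=C/[C@H](OC(C)=O)[C@@H](C)CO[Si](C)(C)C(C)(C)C
F5 | step 8 | (3R,4E,6R)-7-(tert-butyldimethylsilyloxy)-3-(furan-2-yl)-6-methylhept-4-enoic acid | OC(=O)C[C@@H](c1ccco1)/C=C/[C@@H](C)CO[Si](C)(C)C(C)(C)C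
F6 | step 8 | (S)-4-benzyl-3-[(3R,4E,6R)-7-(tert-butyldimethylsilyloxy)-3-(furan-2-yl)-6-methylhept-4-enoyl]oxazolidin-2-one | O=C1OC[C@H](Cc2ccccc2)N1C(=O)C[C@@H](c1ccco1)/C=C/[C@@H](C)CO[Si](C)(C)C(C)(C)C
F7 | step 8 | (2Z,4R)-5-(tert-butyldiphenylsilyloxy)-4-methylpent-2-en-1-ol | CC(C)(C)[Si](c1ccccc1)(c1ccccc1)OC[C@H](C)/C=C\CO
F8 | step 8 | {[(2R,3Z)-5-bromo-2-methylpent-3-en-1-yl]oxy}(tert-butyl)diphenylsilane | CC(C)(C)[Si](c1ccccc1)(c1ccccc1)OC[C@H](C)/C=C\CBr
F9 | step 8 | (S)-4-benzyl-3-[(2S,3S,4E,6R)-7-(tert-butyldimethylsilyloxy)-2-[(2Z,4R)-5-(tert-butyldiphenylsilyloxy)-4-methylpent-2-en-1-yl]-3-(furan-2-yl)-6-methylhept-4-enoyl]oxazolidin-2-one | O=C1OC[C@H](Cc2ccccc2)N1C(=O)[C@@H](C/C=C\[C@@H](C)CO[Si](c2ccccc2)(c2ccccc2)C(C)(C)C)[C@@H](c1ccco1)/C=C/[C@@H](C)CO[Si](C)(C)C(C)(C)C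
F10 | step 11 | (2S,3S,6R)-7-(tert-butyldimethylsilyloxy)-2-[(4R)-5-(tert-butyldiphenylsilyloxy)-4-methylpentyl]-3-(furan-2-yl)-6-methylheptan-1-ol | CC(C)(C)[Si](c1ccccc1)(c1ccccc1)OC[C@H](C)CCC[C@H](CO)[C@@H](c1ccco1)CC[C@@H](C)CO[Si](C)(C)C(C)(C)C
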